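**Plan**
Labels: C1 acylated bridgehead, C2 ring C=O, C3 olefinic CH, C4 enolic C–OH, C5 prenylated bridgehead, C6 CH2, C7 CH(prenyl), C8 C(CH3)(4-methylpent-3-enyl), C9 keto bridge. Ring A = C1–C2–C3–C4–C5–C9, ring B = C1–C9–C5–C6–C7–C8.
Cuts, in order: C1–acyl. Then C2–C3 and C3–C4, with C3 supplied by methyl phenyl sulfone. Then C5–prenyl and C8–homoprenyl. Last, C5–C6 and C1=C8 of ring B.
Enabling feature: the chain C2–C1–C9–C5–C4 carries the 1,3,5-oxygenation of a 3-oxopentanedioate. C6–C7–C8 with the C8 methyl is a methyl ketone whose α-carbon (C7) bears the prenyl group and an exocyclic CH2 (C6), so ring B splits into a C5 bis-nucleophile and a C3 bis-electrophile.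
Forward: ring B is made first by a [3+3] Michael–Knoevenagel annulation and is then substituted at C8 and C5. Ring A follows by Dieckmann closure of C3 onto C2, and the acyl group is attached last at the bridgehead.
Stereochemistry: C7 is selected by a copper-catalysed kinetic resolution of the racemisable enone. C8 and C5 are set anti to the C7 prenyl group by substrate control, and C1 is fixed by the cis bridging of ring A. The side-chain centre comes from (R)-2-methylbutanoic acid.

Key step: step 3

Assumption: precedent does not predict which enantiomer of 7 the chiral copper catalyst of step 4 consumes faster. A test run fixes the ligand antipode so that (5S)-7 (C7 = S) is the fast-reacting one.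

**Step 1**
Reactants: 1 pentane-2,4-dione; 2 1-bromo-3-methylbut-2-ene (prenyl bromide)
Product: 3 3-(3-methylbut-2-en-1-yl)pentane-2,4-dione
Conditions: K2CO3, acetone, reflux (1 in slight excess)
Reagents that add atoms: none
Why: SN2 C-alkylation of the acetylacetone enolate with an allylic bromide is a standard monoalkylation of a 1,3-diketone, and the excess of 1 should hold back double prenylation.

**Step 2**
Reactants: 3 3-(3-methylbut-2-en-1-yl)pentane-2,4-dione
Product: 4 6-methyl-3-methylidenehept-5-en-2-one
Conditions: 37% aq. HCHO, K2CO3, H2O, rt; used without storage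
Reagents that add atoms: formaldehyde, C=O
Why: Aldol addition to formaldehyde, transfer of one acetyl group from carbon to the new alkoxide (retro-Claisen) and E1cB loss of acetate amount to the known deacetylative methylenation of 3-substituted 2,4-diones.

**Step 3**
Reactants: 4 6-methyl-3-methylidenehept-5-en-2-one; 5 dimethyl 3-oxopentanedioate
Product: 7 dimethyl 4-methyl-5-(3-methylbut-2-en-1-yl)-2-oxocyclohex-3-ene-1,3-dicarboxylate (racemic), via Michael adduct 6 (not isolated)
Conditions: NaOMe (1.0 equiv), MeOH, 0 °C → rt, slow addition of 4 to 5 (1.1 equiv); then 1 M HCl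
Reagents that add atoms: none
Why: Methoxide generates the stabilised carbanion of 5, which adds through the future C5 to the free methylene C6 of 4 to give 6; the second active methylene (C1) then attacks the methyl ketone carbon C8 and the aldol loses water by E1cB, so C5–C6 and C1=C8 form in one operation with both ester carbons (C2, C4) in place. The closest known reaction type is the base-mediated tandem Michael–Knoevenagel annulation of dialkyl 3-oxopentanedioates with α-methylene ketones to 2,6-bis(alkoxycarbonyl)cyclohex-2-enones. Ring B closes by a 6-(enolendo)-exo-trig aldol addition. C5 and C7 arise without control and both exchange afterwards (C5 as a β-keto ester carbon, C7 through the vinylogous enolate), so 7 is racemic and no permanent stereocentre is set here. The step needs only chemoselectivity, Michael addition before condensation; the unhindered, conjugated terminal CH2 secures this against the much less electrophilic ketone carbonyl, and the ketone is attacked only once the nucleophile is tethered. Excess 5 and slow addition of 4 should suppress a second Michael addition at C5 and self-dimerisation of 4, and the dehydration drains the reversible Michael equilibrium.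

**Step 4**
Reactants: 7 dimethyl 4-methyl-5-(3-methylbut-2-en-1-yl)-2-oxocyclohex-3-ene-1,3-dicarboxylate; 8 5-bromo-2-methylpent-2-ene
Product: 10 dimethyl (4R,5S)-4-methyl-5-(3-methylbut-2-en-1-yl)-4-(4-methylpent-3-en-1-yl)-2-oxocyclohexane-1,3-dicarboxylate (C7 S and C8 R in target labels; both ester-bearing carbons enolisable), via Grignard reagent 9 (not isolated)
Conditions: Mg, Et2O, reflux (8 → 9); Cu(OTf)2 (3 mol %), (S)-1-(1-hydroxy-3,3-dimethylbutan-2-yl)-3-mesityl-4,5-dihydroimidazolium hexafluorophosphate (4 mol %), Et2O, −30 °C, 9 (1.55 equiv: 1.0 for the enolic proton, 0.55 for transfer) by syringe pump; 1 M HCl; chromatography to separate unreacted 7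
Reagents that add atoms: none
Why: Proposed new method: the first equivalent of 9 converts the enolic C5–H of 7 into a chelated magnesium enolate, which should suppress uncatalysed attack, while the alkoxide-tethered N-heterocyclic carbene released from the imidazolinium salt binds monovalent copper; the ligated homoprenylcopper species complexes C1=C8 (still activated by the C2 ester and the magnesium-bound C9 oxygen), adds at C8 to a trivalent copper enolate and reductively eliminates to form the C8–CH2 bond. Allylic strain with the C8 methyl holds the C7 prenyl group pseudoaxial, so bond formation is easy only on the face anti to it; for (5S)-7 this is also the face preferred by the catalyst (matched), whereas for the mirror image the two demands oppose each other, so with about half an equivalent of transferable nucleophile the (7S,8R) trans adduct should form selectively, with C8 set anti to C7. Recovered (5R)-7 is racemised with NaOMe in MeOH through its C7 vinylogous enolate and resubmitted. Closest known reaction types: copper/carbene-catalysed enantioselective conjugate addition of Grignard reagents to 3-methylcyclohex-2-enones (quaternary centres), copper-catalysed dialkylzinc addition to 2-alkoxycarbonyl-3-alkylcycloalkenones, kinetic resolution of 4- and 5-substituted cyclohexenones by copper-catalysed dialkylzinc addition, and the achiral trans-selective organocopper addition to enones of this very type.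

**Step 5**
Reactants: 10 conjugate adduct; 2 1-bromo-3-methylbut-2-ene
Product: 11 dimethyl (1R,4R,5S)-4-methyl-1,5-bis(3-methylbut-2-en-1-yl)-4-(4-methylpent-3-en-1-yl)-2-oxocyclohexane-1,3-dicarboxylate (ring C3 = target C1 still epimerisable)
Conditions: NaH (1.05 equiv), THF, 0 °C; then 2, 0 °C → rt
Reagents that add atoms: none
Why: Of the two β-keto ester sites only C5 is accessible (C1 adjoins quaternary C8), and axial alkylation of its enolate in the conformer with the C7 and C8 chains equatorial enters syn to axial H7, which places the new prenyl group trans to the C7 prenyl group as in the known trans-selective alkylation of 4,4,5-trisubstituted 2-oxocyclohexane-1,3-dicarboxylates.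

**Step 6**
Reactants: 11 C5-prenylated diester; 12 methyl phenyl sulfone
Product: 14 methyl (3R,5S,6R)-6-methyl-3,5-bis(3-methylbut-2-en-1-yl)-6-(4-methylpent-3-en-1-yl)-2-oxo-3-[(phenylsulfonyl)acetyl]cyclohexane-1-carboxylate, via lithiated sulfone 13 (not isolated)
Conditions: 12 (3.5 equiv), n-BuLi (3.5 equiv), THF, −78 → 0 °C; 11, 0 °C → rt; AcOH
Reagents that add atoms: none
Why: The first equivalent of 13 turns the C1 β-keto ester into its lithium enolate, which shields C9 and C2, so the Claisen-type acylation of the α-sulfonyl carbanion takes place only at the non-enolisable C4 ester and stops at the ketone stage because the β-keto sulfone is deprotonated at once.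

**Step 7**
Reactants: 14 β-keto sulfone
Product: 15 (1S,5S,7S,8R)-4-hydroxy-8-methyl-5,7-bis(3-methylbut-2-en-1-yl)-8-(4-methylpent-3-en-1-yl)-3-(phenylsulfonyl)bicyclo[3.3.1]non-3-ene-2,9-dione
Conditions: KOt-Bu (1.1 equiv), THF, 0 → 60 °C; then 1 M HCl
Reagents that add atoms: none
Why: Dieckmann condensation (6-exo-trig): one equivalent of base places the charge on C3 because the β-keto sulfone is more acidic than the hindered C1 β-keto ester, so C1 stays tetrahedral and its ester electrophilic; C3 can reach C2 only when the two acyl branches stand cis-diaxial on ring B, which fixes the previously epimerisable C1 as drawn, and deprotonation of the strongly acidic 2-sulfonyl-1,3-dione by the released methoxide pulls the equilibrium over.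

**Step 8**
Reactants: 15 3-sulfonyl trione
Product: 16 (1R,5S,7S,8R)-4-hydroxy-8-methyl-5,7-bis(3-methylbut-2-en-1-yl)-8-(4-methylpent-3-en-1-yl)bicyclo[3.3.1]non-3-ene-2,9-dione
Conditions: Zn dust, AcOH/THF, rt → 40 °C
Reagents that add atoms: none
Why: Two-electron reduction of the α-sulfonyl dicarbonyl unit through its triketo tautomer expels benzenesulfinate (standard reductive desulfonylation of β-keto sulfones) and leaves the trisubstituted alkenes, the hindered C9 ketone and all stereocentres untouched.

**Step 9**
Reactants: 16 bicyclic trione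
Product: 17 (1R,5S,7S,8R)-4-methoxy-8-methyl-5,7-bis(3-methylbut-2-en-1-yl)-8-(4-methylpent-3-en-1-yl)bicyclo[3.3.1]non-3-ene-2,9-dione
Conditions: Me2SO4, K2CO3, acetone, rt; chromatographic separation of the O-regioisomers
Reagents that add atoms: dimethyl sulfate, COS(=O)(=O)OC
Why: O-methylation of the vinylogous acid with a hard electrophile is routine for this bicyclic class; the 2-methoxy regioisomer expected alongside is hydrolysed back to 16 (LiOH, aq. dioxane) and recycled, and the 4-methoxy isomer is kept because it leaves C1–H flanked by two carbonyl groups.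

**Step 10**
Reactants: 17 4-methoxy enone
Product: 19 (1S,5S,7S,8R)-4-methoxy-8-methyl-5,7-bis(3-methylbut-2-en-1-yl)-8-(4-methylpent-3-en-1-yl)-3-(trimethylsilyl)bicyclo[3.3.1]non-3-ene-2,9-dione, via 3-lithio enone 18 (not isolated)
Conditions: 2,2,6,6-tetramethylpiperidine, n-BuLi, TMSCl, THF, −78 °C (in situ quench)
Reagents that add atoms: chlorotrimethylsilane, C[Si](C)(C)Cl
Why: The vinylic C3–H is the kinetically most acidic site of such methoxy enones when the bridgehead adjoins a quaternary carbon, and its lithiation with in situ silylation is the established way to block C3 before bridgehead chemistry.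

**Step 11**
Reactants: 20 (R)-2-methylbutanoic acid
Product: 21 (R)-2-methylbutan-1-ol
Conditions: LiAlH4, Et2O, 0 °C → rt; then H2O
Reagents that add atoms: none
Why: Hydride reduction of a carboxylic acid goes through the carboxylate and does not involve the α-C–H, so the stereocentre is preserved.

**Step 12**
Reactants: 21 (R)-2-methylbutan-1-ol
Product: 22 (R)-2-methylbutanal
Conditions: TEMPO (1 mol %), KBr (10 mol %), NaOCl (1.1 equiv, pH 9.5), CH2Cl2/H2O, 0 °C; dried solution used directly
Reagents that add atoms: none
Why: The oxoammonium-mediated two-phase bleach oxidation is the standard preparation of enantiopure 2-methylbutanal and is fast and mild enough to leave the α-centre intact.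

**Step 13**
Reactants: 19 C3-silylated methoxy enone; 22 (R)-2-methylbutanal
Product: 24 (1R,5S,7S,8R)-1-[(2R)-1-hydroxy-2-methylbutyl]-4-methoxy-8-methyl-5,7-bis(3-methylbut-2-en-1-yl)-8-(4-methylpent-3-en-1-yl)-3-(trimethylsilyl)bicyclo[3.3.1]non-3-ene-2,9-dione (either carbinol epimer), via bridgehead organolithium 23 (not isolated)
Conditions: LiTMP (from 2,2,6,6-tetramethylpiperidine and n-BuLi, 3 equiv), THF, −78 → 0 °C; 22 (5 equiv), −78 °C; AcOH
Reagents that add atoms: none
Why: Bridgehead lithiation of C3-blocked 4-methoxybicyclo[3.3.1]non-3-ene-2,9-diones at the carbon between two carbonyl groups, followed by electrophilic trapping, is established; the bridgehead carbanion cannot invert so C1 keeps its configuration, the aldehyde (unlike an acyl chloride or cyanide) offers no ketene pathway so its α-centre is carried over, and the new carbinol centre is erased in step 14.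

**Step 14**
Reactants: 24 bridgehead carbinol
Product: 25 (1R,5S,7S,8R)-4-methoxy-8-methyl-1-[(2R)-2-methylbutanoyl]-5,7-bis(3-methylbut-2-en-1-yl)-8-(4-methylpent-3-en-1-yl)-3-(trimethylsilyl)bicyclo[3.3.1]non-3-ene-2,9-dione
Conditions: Dess–Martin periodinane, CH2Cl2, rt
Reagents that add atoms: none
Why: The periodinane oxidises hindered bridgehead carbinols of this type under nearly neutral conditions that touch neither the alkenes, the enol ether, the vinylsilane nor the α-stereocentre.

**Step 15**
Reactants: 25 silylated acyl compound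
Product: 26 (1S,5S,7S,8R)-4-methoxy-8-methyl-1-[(2R)-2-methylbutanoyl]-5,7-bis(3-methylbut-2-en-1-yl)-8-(4-methylpent-3-en-1-yl)bicyclo[3.3.1]non-3-ene-2,9-dione
Conditions: n-Bu4NF, AcOH, THF, 0 °C → rt
Reagents that add atoms: none
Why: Fluoride-induced protodesilylation of the α-silyl enone is the usual release of the C3 blocking group, and the acetic acid buffer keeps the medium too weakly basic to enolise the side-chain ketone.

**Step 16**
Reactants: 26 O-methyl ether of the target
Product: 27 (1S,5S,7S,8R)-4-hydroxy-8-methyl-1-[(2R)-2-methylbutanoyl]-5,7-bis(3-methylbut-2-en-1-yl)-8-(4-methylpent-3-en-1-yl)bicyclo[3.3.1]non-3-ene-2,9-dione (target)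
Conditions: LiCl, DMSO, 120 °C; then dilute HCl
Reagents that add atoms: none
Why: Chloride attacks the O-methyl group of the vinylogous ester (SN2, Krapcho-type dealkylation), a neutral method established for methyl enol ethers of this bicyclic class, and the weakly basic β-diketonate formed cannot epimerise the side chain, so no stereocentre is touched.

**Compound list**
1 | pentane-2,4-dione | CC(=O)CC(C)=O | starting material
2 | 1-bromo-3-methylbut-2-ene | CC(C)=CCBr | starting material
3 | 3-(3-methylbut-2-en-1-yl)pentane-2,4-dione | CC(=O)C(CC=C(C)C)C(C)=O | intermediate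
4 | 6-methyl-3-methylidenehept-5-en-2-one | CC(=O)C(=C)CC=C(C)C | intermediate
5 | dimethyl 3-oxopentanedioate | COC(=O)CC(=O)CC(=O)OC | starting material
6 | dimethyl 2-(2-acetyl-5-methylhex-4-en-1-yl)-3-oxopentanedioate (Michael adduct, not isolated) | COC(=O)CC(=O)C(CC(CC=C(C)C)C(C)=O)C(=O)OC | intermediate
7 | dimethyl 4-methyl-5-(3-methylbut-2-en-1-yl)-2-oxocyclohex-3-ene-1,3-dicarboxylate (racemic) | COC(=O)C1=C(C)C(CC=C(C)C)CC(C(=O)OC)C1=O | intermediate
8 | 5-bromo-2-methylpent-2-ene | CC(C)=CCCBr | starting material
9 | (4-methylpent-3-en-1-yl)magnesium bromide (not isolated) | CC(C)=CCC[Mg]Br | intermediate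
10 | dimethyl (4R,5S)-4-methyl-5-(3-methylbut-2-en-1-yl)-4-(4-methylpent-3-en-1-yl)-2-oxocyclohexane-1,3-dicarboxylate | COC(=O)C1C(=O)C(C(=O)OC)C[C@H](CC=C(C)C)[C@@]1(C)CCC=C(C)C | intermediate
11 | dimethyl (1R,4R,5S)-4-methyl-1,5-bis(3-methylbut-2-en-1-yl)-4-(4-methylpent-3-en-1-yl)-2-oxocyclohexane-1,3-dicarboxylate | COC(=O)C1C(=O)[C@](CC=C(C)C)(C(=O)OC)C[C@H](CC=C(C)C)[C@@]1(C)CCC=C(C)C | intermediate
12 | methyl phenyl sulfone | CS(=O)(=O)c1ccccc1 | starting material
13 | [(phenylsulfonyl)methyl]lithium (not isolated) | [Li]CS(=O)(=O)c1ccccc1 | intermediate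
14 | methyl (3R,5S,6R)-6-methyl-3,5-bis(3-methylbut-2-en-1-yl)-6-(4-methylpent-3-en-1-yl)-2-oxo-3-[(phenylsulfonyl)acetyl]cyclohexane-1-carboxylate | COC(=O)C1C(=O)[C@](CC=C(C)C)(C(=O)CS(=O)(=O)c2ccccc2)C[C@H](CC=C(C)C)[C@@]1(C)CCC=C(C)C | intermediate
15 | (1S,5S,7S,8R)-4-hydroxy-8-methyl-5,7-bis(3-methylbut-2-en-1-yl)-8-(4-methylpent-3-en-1-yl)-3-(phenylsulfonyl)bicyclo[3.3.1]non-3-ene-2,9-dione | [C@H]12C(=O)C(S(=O)(=O)c3ccccc3)=C(O)[C@](CC=C(C)C)(C[C@H](CC=C(C)C)[C@@]1(C)CCC=C(C)C)C2=O | intermediate
16 | (1R,5S,7S,8R)-4-hydroxy-8-methyl-5,7-bis(3-methylbut-2-en-1-yl)-8-(4-methylpent-3-en-1-yl)bicyclo[3.3.1]non-3-ene-2,9-dione | [C@H]12C(=O)C=C(O)[C@](CC=C(C)C)(C[C@H](CC=C(C)C)[C@@]1(C)CCC=C(C)C)C2=O | intermediate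
17 | (1R,5S,7S,8R)-4-methoxy-8-methyl-5,7-bis(3-methylbut-2-en-1-yl)-8-(4-methylpent-3-en-1-yl)bicyclo[3.3.1]non-3-ene-2,9-dione | [C@H]12C(=O)C=C(OC)[C@](CC=C(C)C)(C[C@H](CC=C(C)C)[C@@]1(C)CCC=C(C)C)C2=O | intermediate
18 | 3-lithio derivative of 17 (not isolated) | [C@H]12C(=O)C([Li])=C(OC)[C@](CC=C(C)C)(C[C@H](CC=C(C)C)[C@@]1(C)CCC=C(C)C)C2=O | intermediate
19 | (1S,5S,7S,8R)-4-methoxy-8-methyl-5,7-bis(3-methylbut-2-en-1-yl)-8-(4-methylpent-3-en-1-yl)-3-(trimethylsilyl)bicyclo[3.3.1]non-3-ene-2,9-dione | [C@H]12C(=O)C([Si](C)(C)C)=C(OC)[C@](CC=C(C)C)(C[C@H](CC=C(C)C)[C@@]1(C)CCC=C(C)C)C2=O | intermediate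
20 | (R)-2-methylbutanoic acid | CC[C@@H](C)C(=O)O | starting material
21 | (R)-2-methylbutan-1-ol | CC[C@@H](C)CO | intermediate
22 | (R)-2-methylbutanal | CC[C@@H](C)C=O | intermediate
23 | 1-lithio derivative of 19 (bridgehead organolithium, not isolated) | [Li][C@]12C(=O)C([Si](C)(C)C)=C(OC)[C@](CC=C(C)C)(C[C@H](CC=C(C)C)[C@@]1(C)CCC=C(C)C)C2=O | intermediate
24 | (1R,5S,7S,8R)-1-[(2R)-1-hydroxy-2-methylbutyl]-4-methoxy-8-methyl-5,7-bis(3-methylbut-2-en-1-yl)-8-(4-methylpent-3-en-1-yl)-3-(trimethylsilyl)bicyclo[3.3.1]non-3-ene-2,9-dione (carbinol centre undefined) | CC[C@@H](C)C(O)[C@]12C(=O)C([Si](C)(C)C)=C(OC)[C@](CC=C(C)C)(C[C@H](CC=C(C)C)[C@@]1(C)CCC=C(C)C)C2=O | intermediate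
25 | (1R,5S,7S,8R)-4-methoxy-8-methyl-1-[(2R)-2-methylbutanoyl]-5,7-bis(3-methylbut-2-en-1-yl)-8-(4-methylpent-3-en-1-yl)-3-(trimethylsilyl)bicyclo[3.3.1]non-3-ene-2,9-dione | CC[C@@H](C)C(=O)[C@]12C(=O)C([Si](C)(C)C)=C(OC)[C@](CC=C(C)C)(C[C@H](CC=C(C)C)[C@@]1(C)CCC=C(C)C)C2=O | intermediate
26 | (1S,5S,7S,8R)-4-methoxy-8-methyl-1-[(2R)-2-methylbutanoyl]-5,7-bis(3-methylbut-2-en-1-yl)-8-(4-methylpent-3-en-1-yl)bicyclo[3.3.1]non-3-ene-2,9-dione | CC[C@@H](C)C(=O)[C@]12C(=O)C=C(OC)[C@](CC=C(C)C)(C[C@H](CC=C(C)C)[C@@]1(C)CCC=C(C)C)C2=O | intermediate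
27 | (1S,5S,7S,8R)-4-hydroxy-8-methyl-1-[(2R)-2-methylbutanoyl]-5,7-bis(3-methylbut-2-en-1-yl)-8-(4-methylpent-3-en-1-yl)bicyclo[3.3.1]non-3-ene-2,9-dione | CC[C@@H](C)C(=O)[C@]12C(=O)C=C(O)[C@](CC=C(C)C)(C[C@H](CC=C(C)C)[C@@]1(C)CCC=C(C)C)C2=O | target

**Step count**
Total steps: 16. Longest linear sequence: 14 (steps 1–10 and 13–16). Steps 11 and 12 form the side branch.

**Steps most likely to fail**

Step 4 (new method). The ligated copper species may turn over too slowly on the magnesium enolate, or may discriminate too weakly between its two enantiomers, so that the enantiomeric purity of the adduct erodes. The fallback sets out from 7 and returns at 10.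
- 7 is treated with excess 9 and stoichiometric CuBr·SMe2 in THF (−78 → −20 °C). This achiral organocopper addition is known for this enone class and gives the racemic trans adduct F1.
- Condensation with (R)-1-phenylethylamine (cat. AcOH, toluene, molecular sieves) converts it into two diastereomeric β-enamino esters, the (7S,8R) enamino ester F2 and the (7R,8S) enamino ester F3. These are separated by crystallisation or chromatography.
- Hydrolysis of F2 with aqueous AcOH/THF returns enantiopure 10.

Step 7. The bulky sulfonyl-stabilised carbanion may attack the neopentyl-type C2 ester too slowly. Proton shuffling to the unreactive C1 enolate and retro-Claisen cleavage by the liberated methoxide could then take over. The fallback sets out from 11 and returns at 16, bypassing 14, 15 and step 8.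
- 11 is condensed with excess tert-butyl acetate/LDA (THF, −78 → 0 °C). The C1 enolate again protects C9 and C2, and the product is the tert-butyl β-keto ester F4, whose flatter and more nucleophilic carbanion is closed with one equivalent of KOt-Bu.
- This gives the 3-tert-butoxycarbonyl trione F5.
- TMSOTf/2,6-lutidine in CH2Cl2 followed by aqueous work-up cleaves the tert-butyl ester, and the resulting acid decarboxylates to 16.

Step 13. The hindered bridgehead carbanion and the excess amide base may abstract the α-proton of the aldehyde instead of adding to it, which returns 19. The fallback sets out from 19 and returns at 24.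
- The lithiated species 23 is quenched with iodine to give the bridgehead iodide F6.
- Iodine–magnesium exchange with i-PrMgCl (THF, −78 °C) gives the amide-free and less basic bridgehead magnesium chloride F7.
- F7 is added to 22 to give 24. This sequence is known for installing branched acyl groups at such bridgeheads.

**Further compounds**
F1 | step 4 | racemic trans adduct (10 together with its mirror image) | COC(=O)C1C(=O)C(C(=O)OC)C[C@H](CC=C(C)C)[C@@]1(C)CCC=C(C)C.COC(=O)C1C(=O)C(C(=O)OC)C[C@@H](CC=C(C)C)[C@]1(C)CCC=C(C)C
F2 | step 4 | (7S,8R) β-enamino ester of 10 with (R)-1-phenylethylamine | COC(=O)C1=C(N[C@H](C)c2ccccc2)C(C(=O)OC)[C@](C)(CCC=C(C)C)[C@@H](CC=C(C)C)C1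
F3 | step 4 | (7R,8S) β-enamino ester of the mirror image of 10 with (R)-1-phenylethylamine | COC(=O)C1=C(N[C@H](C)c2ccccc2)C(C(=O)OC)[C@@](C)(CCC=C(C)C)[C@H](CC=C(C)C)C1
F4 | step 7 | methyl (3S,5S,6R)-3-(3-tert-butoxy-3-oxopropanoyl)-6-methyl-3,5-bis(3-methylbut-2-en-1-yl)-6-(4-methylpent-3-en-1-yl)-2-oxocyclohexane-1-carboxylate | COC(=O)C1C(=O)[C@](CC=C(C)C)(C(=O)CC(=O)OC(C)(C)C)C[C@H](CC=C(C)C)[C@@]1(C)CCC=C(C)C
F5 | step 7 | tert-butyl 4-hydroxy-8-methyl-5,7-bis(3-methylbut-2-en-1-yl)-8-(4-methylpent-3-en-1-yl)-2,9-dioxobicyclo[3.3.1]non-3-ene-3-carboxylate (core configured as in 16) | [C@H]12C(=O)C(C(=O)OC(C)(C)C)=C(O)[C@](CC=C(C)C)(C[C@H](CC=C(C)C)[C@@]1(C)CCC=C(C)C)C2=O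
F6 | step 13 | 1-iodo derivative of 19 (bridgehead iodide) | I[C@]12C(=O)C([Si](C)(C)C)=C(OC)[C@](CC=C(C)C)(C[C@H](CC=C(C)C)[C@@]1(C)CCC=C(C)C)C2=O
F7 | step 13 | 1-(chloromagnesio) derivative of 19 (bridgehead Grignard reagent) | Cl[Mg][C@]12C(=O)C([Si](C)(C)C)=C(OC)[C@](CC=C(C)C)(C[C@H](CC=C(C)C)[C@@]1(C)CCC=C(C)C)C2=O
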